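**Plan**
1. Eudesmane numbering is used throughout (ring A = C5–C10, ring B = C1–C5/C10, C14 = CH2O on C10, C15 = CH3 on C4). The retrosynthesis cuts, in order: the three esters; the C7 isopropenyl group, back to a lactone carbonyl C11 held on O9; the C6–C7 bond of ring A; then C9–C10 (aldol) and C10–C14 (hydroxymethylation), which leads to (S)-carvone.
2. Enabling feature: on ring A, O9 and the carbon substituent on C7 are 1,3-cis (both anti to C14), so C11 can be the carbonyl of a γ-butyrolactone on O9 whose α-carbon is C7. In ring B the C2 oxygen is conjugated through C3=C4 to a C5=C6 methylene, so a C2 ketone makes C6 an acceptor.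
3. Forward: ring B is the carvone ring (carvone C1/C2/C3/C4/C5/C6/CH3 = C5/C4/C3/C2/C1/C10/C15). The carvone isopropenyl group is a masked C1 oxygen (Criegee). The carvone ketone is transposed into the C2 ketone/C5=CH2 dienone (dienyl triflate, methylation, singlet oxygen, dehydration).
4. Ring A closes last, by 1,6-Michael addition of the lactone enolate (C7) to C6, giving a bridged lactone. CH3Li and a Wittig reaction then turn C11 into the isopropenyl group, and the 1,2-diol is differentiated through a cyclic orthoacetate.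
5. Stereochemistry: C1 from (S)-carvone; C10 and C9 from two enolate reactions anti to the isopropenyl group (chair aldol for C9); C7 enforced by the lactone ring and C5 by equilibration in the key step; C2 by hydride attack anti to C14.

Key step: step 9

Step 1
Reactants: 1 (S)-carvone; 2 formaldehyde
Product: 3 trans-6-(hydroxymethyl)carvone
Conditions: LiN(iPr)2, THF, −78 °C; CH2O (gas from cracked paraformaldehyde), −78 °C; AcOH
Reagents that add atoms: formaldehyde (C=O)
Why: The kinetic cross-conjugated lithium enolate (deprotonation at carvone C6) undergoes an aldol addition to formaldehyde anti to the isopropenyl group, which installs C14; the new centre is re-enolised in step 3, so its configuration is not critical.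

Step 2
Reactants: 3 trans-6-(hydroxymethyl)carvone; 4 tert-butyl(chloro)diphenylsilane
Product: 5 silyl ether of 3
Conditions: imidazole, DMF, 0 °C → rt
Reagents that add atoms: tert-butyl(chloro)diphenylsilane (CC(C)(C)[Si](Cl)(c1ccccc1)c1ccccc1)
Why: Standard silylation of the primary alcohol, which blocks retro-aldol loss of formaldehyde and gives a C14 ether that should survive every later step up to fluoride.

Step 3
Reactants: 5 silyl ether of 3; 6 methyl 4-oxobutanoate
Product: 8 keto lactone (quaternary C10 and C9 set), via aldol hydroxy ester 7 (not isolated)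
Conditions: LiN(iPr)2, THF, −78 °C; 6, −78 °C; AcOH; then PPTS (cat.), PhH, 50 °C
Reagents that add atoms: methyl 4-oxobutanoate (COC(=O)CCC=O)
Why: The tetrasubstituted enolate adds to the aldehyde (aldol reaction) on the face anti to the neighbouring isopropenyl group, which sets C10 with C14 cis to that group; a closed chair (Zimmerman–Traxler) transition state with the aldehyde chain equatorial puts the new oxygen anti to ring carbon C1 and should give 9S, and acid-catalysed lactonisation then removes the retro-aldol pathway.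

Step 4
Reactants: 8 keto lactone; 9 ozone; 10 methanol; 11 acetic anhydride
Product: 13 keto lactone C1 acetate, via methoxy hydroperoxide 12 (not isolated)
Conditions: O3, CH2Cl2/MeOH, −78 °C; then Ac2O, Et3N, DMAP (cat.), 0 °C → rt
Reagents that add atoms: ozone ([O-][O+]=O); methanol (CO)
Why: Ozone should cleave the electron-rich 1,1-disubstituted alkene in preference to the enone C=C, and the acetylated α-methoxy hydroperoxide undergoes Criegee rearrangement (C1 migrates from carbon to oxygen with retention), so the isopropenyl group becomes an acetate with the carvone configuration kept; the alkyl oxygen comes from ozone and the carbonyl oxygen from the methoxy group.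

Step 5
Reactants: 13 keto lactone C1 acetate; 14 trifluoromethanesulfonic anhydride
Product: 15 dienyl triflate
Conditions: Tf2O, 2,6-di-tert-butyl-4-methylpyridine, CH2Cl2, 0 °C → rt
Reagents that add atoms: trifluoromethanesulfonic anhydride (O=S(=O)(OS(=O)(=O)C(F)(F)F)C(F)(F)F)
Why: Because C10 is quaternary the enone can enolise only toward C2, so O-triflation followed by γ-deprotonation (enone to dienyl triflate) should give a single cyclohexa-1,3-dienyl triflate without forming an electron-rich dienolate that could expel the C1 acetate.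

Step 6
Reactants: 15 dienyl triflate; 16 tetramethylstannane
Product: 17 diene acetate (C6 methyl on C5)
Conditions: Me4Sn, Pd(PPh3)4 (cat.), LiCl, THF, 65 °C
Reagents that add atoms: tetramethylstannane (C[Sn](C)(C)C)
Why: Stille coupling of the vinyl triflate installs C6 under neutral conditions that tolerate lactone and acetate; oxidative addition of zerovalent palladium to the triflate should outpace ionisation of the hindered allylic acetate, for which the stannane is in any case a poor partner.

Step 7
Reactants: 17 diene acetate; 18 dioxygen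
Product: 20 C5-hydroxy C2-enone, via endoperoxide 19 (not isolated)
Conditions: O2, visible light, tetraphenylporphyrin (cat.), CH2Cl2, −78 °C; then Et3N, 0 °C → rt
Reagents that add atoms: dioxygen (O=O)
Why: The cisoid cyclohexa-1,3-diene adds singlet oxygen in a [4+2] cycloaddition, and Kornblum–DeLaMare fragmentation can remove only the single bridgehead hydrogen (on C2), so the ketone appears at C2 and the tertiary alcohol at C5; the face of attack is irrelevant because C2 and C5 both become sp2 later.

Step 8
Reactants: 20 C5-hydroxy C2-enone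
Product: 21 acetoxy dienone (C5=C6 methylene)
Conditions: Burgess reagent (MeO2CNSO2NEt3), PhMe, 60 °C
Reagents that add atoms: none
Why: Burgess dehydration (syn elimination) of the tertiary alcohol can only take a hydrogen from the C6 methyl group, since C10 is quaternary and C4 is sp2, so the linear dienone O=C2–C3=C4–C5=C6 should form regiospecifically.

Step 9
Reactants: 21 acetoxy dienone
Product: 23 tricyclic hydroxy enone lactone (ring A closed), via hydroxy dienone 22 (not isolated)
Conditions: KOtBu (3 equiv), THF/t-BuOH, 0 °C → rt; AcOH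
Reagents that add atoms: none
Why: tert-Butoxide first cleaves the activated α-keto acetate, and the C1 alkoxide then shields C1–H from enolisation; the reversibly formed lactone enolate (C7) adds to C6, the unsubstituted terminus of the dienone (vinylogous 1,6-Michael addition), and the extended enolate is protonated at C5 under the equilibrating conditions. The closest known reaction type is the base-mediated intramolecular Michael addition of an ester or ketone enolate that builds a bicyclo[3.2.1] system from a five-membered ring carrying a three-atom tether. Ring A closes 6-endo-trig with respect to the C5=C6 acceptor, with the enolate C=C exocyclic to the new ring. C7 is controlled by the temporary ring: the enolate carbon belongs to the lactone anchored on O9, so the C6–C7 bond can form only on the lactone face that carries C10, which forces the C7–C11 bond cis to O9 (both anti to C14) against the usual equatorial preference. C5 is controlled thermodynamically: in the bridged lactone the position on C5 under the lactone bridge can hold only hydrogen, so the C5–C4 bond goes exo and the trans-fused decalin results, while the C1 hydroxyl stays equatorial. The step needs 1,6- over 1,4- and 1,2-addition and reaction through the lactone enolate only; C6 is the one unhindered acceptor carbon, the 1,2-aldol adduct is reversible, 1,4-addition would create a quaternary carbon in a more strained bridged ring, and among the enolates in equilibrium only the lactone enolate has an irreversible exit.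

Step 10
Reactants: 23 tricyclic hydroxy enone lactone
Product: 24 cis-1,2-diol lactone
Conditions: NaBH4, CeCl3·7H2O, MeOH/CH2Cl2, −78 °C
Reagents that add atoms: none
Why: Luche 1,2-reduction, in which hydride should approach C2 anti to the axial C14 substituent on C10 (1,3-diaxial shielding, as for 2-oxo steroids with an angular methyl group), giving the pseudo-axial 2-OH cis to 1-OH and C14; the lactone is inert at this temperature.

Step 11
Reactants: 24 cis-1,2-diol lactone; 25 methyllithium
Product: 26 methyl hemiketal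
Conditions: CH3Li (4 equiv), THF, −78 °C; AcOH, −78 °C
Reagents that add atoms: methyllithium ([Li]C)
Why: Single nucleophilic addition to the bridged lactone, whose tetrahedral intermediate should not collapse at −78 °C and whose bridgehead α-carbon C7 cannot be enolised, gives the methyl hemiketal (a masked C7 acetyl group); two equivalents are consumed by the hydroxyl groups.

Step 12
Reactants: 26 methyl hemiketal; 27 methyltriphenylphosphonium bromide
Product: 29 triol with C7 isopropenyl, via hydroxy methyl ketone 28 (not isolated)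
Conditions: Ph3PCH3Br, KOtBu, THF, 0 → 50 °C
Reagents that add atoms: methyltriphenylphosphonium bromide, as its ylide (C[P+](c1ccccc1)(c1ccccc1)c1ccccc1.[Br-])
Why: Wittig methylenation of the ketone tautomer that is in equilibrium with the hemiketal (as with lactols) turns C11 into the isopropenyl group without any regiochemical choice and frees 9-OH; C7 keeps its configuration as long as olefination is faster than enolisation of the transient ketone.

Step 13
Reactants: 29 triol with C7 isopropenyl; 30 trimethyl orthoacetate; 11 acetic anhydride; 31 water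
Product: 34 2,9-diacetate with free 1-OH, via cyclic orthoacetate 32 (not isolated), via orthoacetate 9-acetate 33 (not isolated)
Conditions: CH3C(OMe)3, PPTS (cat.), CH2Cl2, rt; then Ac2O, pyridine, DMAP, rt; then AcOH/H2O/THF, 0 °C
Reagents that add atoms: trimethyl orthoacetate (CC(OC)(OC)OC); acetic anhydride (CC(=O)OC(C)=O); water (O)
Why: The cis-1,2-diol forms a five-membered cyclic orthoacetate, the remaining 9-OH is acetylated, and mild aqueous acid opens the 2-methoxy-1,3-dioxolane to the hydroxy acetate with the ester on the pseudo-axial oxygen O2 and the equatorial 1-OH free, the usual regiochemistry of cyclic orthoester hydrolysis.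

Step 14
Reactants: 34 2,9-diacetate with free 1-OH; 35 3-methylbut-2-enoyl chloride
Product: 36 fully acylated C14 silyl ether
Conditions: pyridine, DMAP (cat.), CH2Cl2, 0 °C → rt
Reagents that add atoms: 3-methylbut-2-enoyl chloride (CC(C)=CC(Cl)=O)
Why: Acylation of the only free hydroxyl (the tertiary and primary sites are absent or silylated); pyridine/DMAP is chosen over a stronger amine base to avoid deconjugation of the acyl group through the vinylketene.

Step 15
Reactants: 36 fully acylated C14 silyl ether
Product: 37 CNP0320218.1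
Conditions: HF·pyridine, pyridine, THF, 0 °C → rt
Reagents that add atoms: none
Why: Fluoride cleavage of the primary silyl ether under buffered acidic conditions, which should leave the three esters in place and avoid acyl migration toward the liberated 14-OH.

**Compound list**
1 | (S)-(+)-carvone | CC1=CC[C@@H](CC1=O)C(C)=C | starting material
2 | formaldehyde (monomer from paraformaldehyde) | C=O | starting material
3 | (5S,6S)-6-(hydroxymethyl)-2-methyl-5-(prop-1-en-2-yl)cyclohex-2-en-1-one | CC1=CC[C@@H]([C@@H](CO)C1=O)C(C)=C | intermediate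
4 | tert-butyl(chloro)diphenylsilane | CC(C)(C)[Si](Cl)(c1ccccc1)c1ccccc1 | starting material
5 | (5S,6S)-6-{[(tert-butyldiphenylsilyl)oxy]methyl}-2-methyl-5-(prop-1-en-2-yl)cyclohex-2-en-1-one | CC1=CC[C@@H]([C@@H](CO[Si](c2ccccc2)(c2ccccc2)C(C)(C)C)C1=O)C(C)=C | intermediate
6 | methyl 4-oxobutanoate | COC(=O)CCC=O | starting material
7 | methyl (4S)-4-hydroxy-4-[(1R,6R)-1-{[(tert-butyldiphenylsilyl)oxy]methyl}-3-methyl-2-oxo-6-(prop-1-en-2-yl)cyclohex-3-en-1-yl]butanoate | CC1=CC[C@H](C(C)=C)[C@@](CO[Si](c2ccccc2)(c2ccccc2)C(C)(C)C)([C@@H](O)CCC(=O)OC)C1=O | intermediate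
8 | (5S)-5-[(1R,6R)-1-{[(tert-butyldiphenylsilyl)oxy]methyl}-3-methyl-2-oxo-6-(prop-1-en-2-yl)cyclohex-3-en-1-yl]oxolan-2-one | CC1=CC[C@H](C(C)=C)[C@@](CO[Si](c2ccccc2)(c2ccccc2)C(C)(C)C)([C@@H]3CCC(=O)O3)C1=O | intermediate
9 | ozone | [O-][O+]=O | starting material
10 | methanol | CO | starting material
11 | acetic anhydride | CC(=O)OC(C)=O | starting material
12 | α-methoxy hydroperoxide of 8 (isopropenyl replaced by C(CH3)(OCH3)OOH; peroxy carbon unassigned) | CC1=CC[C@H](C(C)(OC)OO)[C@@](CO[Si](c2ccccc2)(c2ccccc2)C(C)(C)C)([C@@H]3CCC(=O)O3)C1=O | intermediate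
13 | (1S,2R)-2-{[(tert-butyldiphenylsilyl)oxy]methyl}-4-methyl-3-oxo-2-[(2S)-5-oxooxolan-2-yl]cyclohex-4-en-1-yl acetate | CC1=CC[C@H](OC(C)=O)[C@@](CO[Si](c2ccccc2)(c2ccccc2)C(C)(C)C)([C@@H]3CCC(=O)O3)C1=O | intermediate
14 | trifluoromethanesulfonic anhydride | O=S(=O)(OS(=O)(=O)C(F)(F)F)C(F)(F)F | starting material
15 | (5S,6R)-5-acetoxy-6-{[(tert-butyldiphenylsilyl)oxy]methyl}-2-methyl-6-[(2S)-5-oxooxolan-2-yl]cyclohexa-1,3-dien-1-yl trifluoromethanesulfonate | FC(F)(F)S(=O)(=O)OC1=C(C)C=C[C@H](OC(C)=O)[C@@]1(CO[Si](c2ccccc2)(c2ccccc2)C(C)(C)C)[C@@H]3CCC(=O)O3 | intermediate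
16 | tetramethylstannane | C[Sn](C)(C)C | starting material
17 | (1S,6S)-6-{[(tert-butyldiphenylsilyl)oxy]methyl}-4,5-dimethyl-6-[(2S)-5-oxooxolan-2-yl]cyclohexa-2,4-dien-1-yl acetate | CC1=C(C)C=C[C@H](OC(C)=O)[C@@]1(CO[Si](c2ccccc2)(c2ccccc2)C(C)(C)C)[C@@H]3CCC(=O)O3 | intermediate
18 | dioxygen | O=O | starting material
19 | endoperoxide of 17 (O–O bridge between C2 and C5; bridgeheads unassigned) | CC12OOC(C=C1C)[C@H](OC(C)=O)[C@@]2(CO[Si](c3ccccc3)(c3ccccc3)C(C)(C)C)[C@@H]4CCC(=O)O4 | intermediate
20 | (1R,2R)-2-{[(tert-butyldiphenylsilyl)oxy]methyl}-3-hydroxy-3,4-dimethyl-6-oxo-2-[(2S)-5-oxooxolan-2-yl]cyclohex-4-en-1-yl acetate (carbinol carbon unassigned) | CC1(O)C(C)=CC(=O)[C@H](OC(C)=O)[C@@]1(CO[Si](c2ccccc2)(c2ccccc2)C(C)(C)C)[C@@H]3CCC(=O)O3 | intermediate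
21 | (1R,2S)-2-{[(tert-butyldiphenylsilyl)oxy]methyl}-4-methyl-3-methylidene-6-oxo-2-[(2S)-5-oxooxolan-2-yl]cyclohex-4-en-1-yl acetate | C=C1C(C)=CC(=O)[C@H](OC(C)=O)[C@@]1(CO[Si](c2ccccc2)(c2ccccc2)C(C)(C)C)[C@@H]3CCC(=O)O3 | intermediate
22 | 1-O-deacetyl derivative of 21 (free α-hydroxy dienone, present as its potassium alkoxide) | C=C1C(C)=CC(=O)[C@H](O)[C@@]1(CO[Si](c2ccccc2)(c2ccccc2)C(C)(C)C)[C@@H]3CCC(=O)O3 | intermediate
23 | (1R,5R,7S,9S,10R)-14-[(tert-butyldiphenylsilyl)oxy]-1-hydroxy-2-oxo-12,13-dinoreudesm-3-en-11-oic acid 11,9-lactone (C11 bridges C7 and O9; rings A/B trans-fused) | O=C1O[C@H]2C[C@@H]1C[C@@H]3C(C)=CC(=O)[C@H](O)[C@@]23CO[Si](c4ccccc4)(c4ccccc4)C(C)(C)C | intermediate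
24 | (1R,2S,5R,7S,9S,10R)-14-[(tert-butyldiphenylsilyl)oxy]-1,2-dihydroxy-12,13-dinoreudesm-3-en-11-oic acid 11,9-lactone | O=C1O[C@H]2C[C@@H]1C[C@@H]3C(C)=C[C@H](O)[C@H](O)[C@@]23CO[Si](c4ccccc4)(c4ccccc4)C(C)(C)C | intermediate
25 | methyllithium | [Li]C | starting material
26 | (1R,2S,5R,7S,9S,10R)-14-[(tert-butyldiphenylsilyl)oxy]-9,11-epoxy-13-noreudesm-3-ene-1,2,11-triol (methyl hemiketal; C11 unassigned) | CC1(O)O[C@H]2C[C@@H]1C[C@@H]3C(C)=C[C@H](O)[C@H](O)[C@@]23CO[Si](c4ccccc4)(c4ccccc4)C(C)(C)C | intermediate
27 | methyltriphenylphosphonium bromide | C[P+](c1ccccc1)(c1ccccc1)c1ccccc1.[Br-] | starting material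
28 | open hydroxy ketone tautomer of 26 (1,2,9-trihydroxy-13-noreudesm-3-en-11-one 14-silyl ether) | CC(=O)[C@@H]1C[C@H](O)[C@@]2(CO[Si](c3ccccc3)(c3ccccc3)C(C)(C)C)[C@H](C1)C(C)=C[C@H](O)[C@@H]2O | intermediate
29 | (1R,2S,5R,7S,9S,10S)-14-[(tert-butyldiphenylsilyl)oxy]eudesma-3,11-diene-1,2,9-triol | C=C(C)[C@@H]1C[C@H](O)[C@@]2(CO[Si](c3ccccc3)(c3ccccc3)C(C)(C)C)[C@H](C1)C(C)=C[C@H](O)[C@@H]2O | intermediate
30 | trimethyl orthoacetate | CC(OC)(OC)OC | starting material
31 | water | O | starting material
32 | 1,2-O-(1-methoxyethylidene) derivative of 29 (orthoester carbon unassigned) | C=C(C)[C@@H]1C[C@H](O)[C@@]2(CO[Si](c3ccccc3)(c3ccccc3)C(C)(C)C)[C@H](C1)C(C)=C[C@@H]4OC(C)(OC)O[C@H]24 | intermediate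
33 | 9-O-acetyl derivative of 32 | C=C(C)[C@@H]1C[C@H](OC(C)=O)[C@@]2(CO[Si](c3ccccc3)(c3ccccc3)C(C)(C)C)[C@H](C1)C(C)=C[C@@H]4OC(C)(OC)O[C@H]24 | intermediate
34 | (1R,2S,5R,7S,9S,10R)-14-[(tert-butyldiphenylsilyl)oxy]-1-hydroxyeudesma-3,11-diene-2,9-diyl diacetate | C=C(C)[C@@H]1C[C@H](OC(C)=O)[C@@]2(CO[Si](c3ccccc3)(c3ccccc3)C(C)(C)C)[C@H](C1)C(C)=C[C@H](OC(C)=O)[C@@H]2O | intermediate
35 | 3-methylbut-2-enoyl chloride | CC(C)=CC(Cl)=O | starting material
36 | (1R,2S,5R,7S,9S,10S)-2,9-diacetoxy-14-[(tert-butyldiphenylsilyl)oxy]eudesma-3,11-dien-1-yl 3-methylbut-2-enoate | C=C(C)[C@@H]1C[C@H](OC(C)=O)[C@@]2(CO[Si](c3ccccc3)(c3ccccc3)C(C)(C)C)[C@H](C1)C(C)=C[C@H](OC(C)=O)[C@@H]2OC(=O)C=C(C)C | intermediate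
37 | CNP0320218.1, (1R,2S,5R,7S,9S,10S)-2,9-diacetoxy-14-hydroxyeudesma-3,11-dien-1-yl 3-methylbut-2-enoate | C=C(C)[C@@H]1C[C@H](OC(C)=O)[C@@]2(CO)[C@H](C1)C(C)=C[C@H](OC(C)=O)[C@@H]2OC(=O)C=C(C)C | target

**Totals**
Total step count: 15. Longest linear sequence: 15 steps (from 1).

**Steps most likely to fail**

Step 9. The base may engage the C1 acetate before it is cleaved (acyl transfer to an enolate oxygen, enolisation at C1), and the enolate may add in the 1,2- or 1,4-sense instead of at C6. The fallback takes the acyl cleavage out of the ring closure and runs the closure on a substrate without any acyl group. It sets out from 17: methanolysis (K2CO3, MeOH, 0 °C) should give the dienol F1, and silylation (Et3SiOTf, 2,6-lutidine, −78 °C) the triethylsilyl ether F2. Photooxygenation followed by Et3N, as in step 7, should lead through the endoperoxide F3 to the hydroxy enone F4, and Burgess dehydration to the dienone F5. Cyclisation with substoichiometric KOtBu in THF/t-BuOH then gives the tricyclic silyl ether F6. HF·pyridine at 0 °C removes the triethylsilyl group in the presence of the primary tert-butyldiphenylsilyl ether, and the route is rejoined at 23.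

Step 3. The hindered tetrasubstituted enolate may react slowly, lose the silyloxy group by β-elimination, revert by retro-aldol before lactonisation, or add with poor selectivity at C9. The fallback replaces the lithium aldol by an irreversible Lewis-acid aldol and sets C9 by reagent control. It sets out from 5: enolisation with LiN(iPr)2 in the presence of Me3SiCl gives the silyl enol ether F7. Mukaiyama aldol addition to 6 (TiCl4, CH2Cl2, −78 °C) gives 7 together with its C9 epimer F8. The mixture is oxidised with Dess–Martin periodinane to the single β-diketone F9. The unconjugated C9 ketone is then reduced with the CBS catalyst enantiomer that delivers 9S (BH3·SMe2), which returns 7; this lactonises with PPTS and rejoins the route at 8.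

Step 12. The hemiketal may fail to open, or the transient C7 acetyl ketone may enolise under the basic ylide and epimerise at C7, driven by relief of the 1,3-diaxial strain. The fallback avoids any enolisable ketone under basic conditions. It sets out from 24: double addition of Me3SiCH2MgCl/CeCl3 (THF, −78 °C → rt) to the lactone gives the bis(silylmethyl) carbinol F10. Peterson elimination on silica gel gives the allylsilane F11. Protodesilylation (TsOH·H2O cat., wet CH2Cl2, 0 °C) then gives the isopropenyl group, with fixed regiochemistry because the two CH2 termini are equivalent, and the route is rejoined at 29.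

**Further compounds**
F1 | step 9 | C1 alcohol of diene 17 | CC1=C(C)C=C[C@H](O)[C@@]1(CO[Si](c2ccccc2)(c2ccccc2)C(C)(C)C)[C@@H]3CCC(=O)O3
F2 | step 9 | C1 triethylsilyl ether of F1 | CC1=C(C)C=C[C@H](O[Si](CC)(CC)CC)[C@@]1(CO[Si](c2ccccc2)(c2ccccc2)C(C)(C)C)[C@@H]3CCC(=O)O3
F3 | step 9 | endoperoxide of F2 (bridgeheads unassigned) | CC12OOC(C=C1C)[C@H](O[Si](CC)(CC)CC)[C@@]2(CO[Si](c3ccccc3)(c3ccccc3)C(C)(C)C)[C@@H]4CCC(=O)O4
F4 | step 9 | C5-hydroxy C2-enone with C1 triethylsilyl ether (carbinol carbon unassigned) | CC1(O)C(C)=CC(=O)[C@H](O[Si](CC)(CC)CC)[C@@]1(CO[Si](c2ccccc2)(c2ccccc2)C(C)(C)C)[C@@H]3CCC(=O)O3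
F5 | step 9 | dienone with C1 triethylsilyl ether | C=C1C(C)=CC(=O)[C@H](O[Si](CC)(CC)CC)[C@@]1(CO[Si](c2ccccc2)(c2ccccc2)C(C)(C)C)[C@@H]3CCC(=O)O3
F6 | step 9 | 1-O-triethylsilyl ether of 23 | O=C1O[C@H]2C[C@@H]1C[C@@H]3C(C)=CC(=O)[C@H](O[Si](CC)(CC)CC)[C@@]23CO[Si](c4ccccc4)(c4ccccc4)C(C)(C)C
F7 | step 3 | trimethylsilyl enol ether of 5 | CC1=CC[C@H](C(C)=C)C(CO[Si](c2ccccc2)(c2ccccc2)C(C)(C)C)=C1O[Si](C)(C)C
F8 | step 3 | C9 epimer of 7 | CC1=CC[C@H](C(C)=C)[C@@](CO[Si](c2ccccc2)(c2ccccc2)C(C)(C)C)([C@H](O)CCC(=O)OC)C1=O
F9 | step 3 | β-diketone (C9 ketone) from 7 and F8 | CC1=CC[C@H](C(C)=C)[C@@](CO[Si](c2ccccc2)(c2ccccc2)C(C)(C)C)(C(=O)CCC(=O)OC)C1=O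
F10 | step 12 | bis(trimethylsilylmethyl) carbinol from 24 | C[Si](C)(C)CC(O)(C[Si](C)(C)C)[C@@H]1C[C@H](O)[C@@]2(CO[Si](c3ccccc3)(c3ccccc3)C(C)(C)C)[C@H](C1)C(C)=C[C@H](O)[C@@H]2O
F11 | step 12 | allylsilane (C12 trimethylsilyl derivative of 29) | C=C(C[Si](C)(C)C)[C@@H]1C[C@H](O)[C@@]2(CO[Si](c3ccccc3)(c3ccccc3)C(C)(C)C)[C@H](C1)C(C)=C[C@H](O)[C@@H]2O
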